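**Plan** (ring positions use the azulene numbering of the target: C3 carbinol, C3a/C8a ring fusion, C4 ester carbon, C7 carbinol)

1. Retrosynthesis: the vanillate C–O bond and the C7 carbinol go back to enone diol 19. The cyclopentanol bond C2–C3 is then cut (Barbier) and the ether bridge C4–O–C8 restored. Finally C8–C8a and C3a–C4 are cut together, giving a 4-methyl-3-oxidopyrylium and an (E)-enone.
2. Enabling feature: the row C4(O)–C5=C6(CH3)–C7(O)–C8H2 of the seven-membered ring is the five-carbon face of a 3-oxidopyrylium (ring oxygen on C4 and C8, oxido on C7). C8a–C3a is an enone C=C whose carbonyl carbon becomes C3.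
3. Forward order: the oxygen-bridged seven-membered ring is made first ([5+2], step 6). One SmI2 operation then opens the bridge and closes the five-membered ring (step 9). Acylation, reduction and desilylation finish.
4. Helpers, all removed on the way: the ether bridge, the C3 ketone (alkene activator, later Barbier acceptor), a thiophenol mask on C5=C6 and two silyl ethers.
5. Stereochemistry: E-alkene geometry plus endo addition fix C4, C3a and C8a. The trans ring fusion follows because the cyclopentane is closed afterwards between trans arms. C3 comes from a chelated Barbier closure. C7 and the absolute configuration come from an (S)-CBS reduction that sorts the racemate.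

Key step: step 6

Remark: 6 and 11 are achiral, so 12–19 and 23 are racemic (names carry rac; the SMILES show the enantiomer that leads to 25). The antipode is removed in step 13.

Step 1
Reactants: 1 tert-butyl(but-3-yn-1-yloxy)dimethylsilane
Product: 3 (E)-tert-butyl[(4-iodo-3-methylbut-3-en-1-yl)oxy]dimethylsilane, via vinylalane 2 (not isolated)
Conditions: AlMe3 (2 equiv), Cp2ZrCl2 (0.2 equiv), CH2Cl2, 0 °C to rt; then I2, THF, −30 °C
Reagents that add atoms: trimethylaluminium C[Al](C)C; iodine II
Why: Zirconium-catalysed Negishi carboalumination adds methyl and aluminium syn across the terminal alkyne with the metal on the terminal carbon, and iodinolysis with retention should give the E trisubstituted vinyl iodide.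

Step 2
Reactants: 3 (E)-tert-butyl[(4-iodo-3-methylbut-3-en-1-yl)oxy]dimethylsilane; 4 N-methoxy-N,2-dimethylpropanamide
Product: 6 (E)-7-[(tert-butyldimethylsilyl)oxy]-2,5-dimethylhept-4-en-3-one, via vinyllithium 5 (not isolated)
Conditions: t-BuLi (2.1 equiv), Et2O, −78 °C; then 4, −78 to 0 °C; aq. NH4Cl
Reagents that add atoms: none
Why: Iodine–lithium exchange gives a configurationally stable vinyllithium that acylates the amide once (Weinreb ketone synthesis), so the enone should keep the E geometry with acyl and methyl cis.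

Step 3
Reactants: 7 methyl 3-methylfuran-2-carboxylate
Product: 8 (3-methylfuran-2-yl)methanol
Conditions: LiAlH4, Et2O, 0 °C
Reagents that add atoms: none
Why: Standard hydride reduction of an aromatic ester to the primary alcohol.

Step 4
Reactants: 8 (3-methylfuran-2-yl)methanol
Product: 9 6-hydroxy-4-methyl-2H-pyran-3(6H)-one
Conditions: NBS, NaHCO3, NaOAc, THF/H2O (4:1), 0 °C
Reagents that add atoms: water O
Why: Achmatowicz rearrangement, in which oxidation of the furan to the ene-dione and recyclisation through the carbinol oxygen give the hydroxypyranone with the furan methyl on C4.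

Step 5
Reactants: 9 6-hydroxy-4-methyl-2H-pyran-3(6H)-one
Product: 10 4-methyl-5-oxo-5,6-dihydro-2H-pyran-2-yl acetate
Conditions: Ac2O, pyridine, 4-(dimethylamino)pyridine (DMAP, cat.), CH2Cl2, 0 °C
Reagents that add atoms: acetic anhydride CC(=O)OC(C)=O
Why: Acylation of the lactol installs the leaving group needed to generate the ylide.

Step 6
Reactants: 10 4-methyl-5-oxo-5,6-dihydro-2H-pyran-2-yl acetate; 6 (E)-7-[(tert-butyldimethylsilyl)oxy]-2,5-dimethylhept-4-en-3-one
Product: 12 rac-(1S,5S,6S,7S)-7-{2-[(tert-butyldimethylsilyl)oxy]ethyl}-3,7-dimethyl-6-(2-methylpropanoyl)-8-oxabicyclo[3.2.1]oct-3-en-2-one, via oxidopyrylium 11 (not isolated)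
Conditions: Et3N (1.2 equiv), 6 (4 equiv, excess recovered), MeCN, 60 °C, 10 added slowly
Reagents that add atoms: none
Why: Et3N eliminates acetic acid from 10 to give the 4-methyl-3-oxidopyrylium 11, a cyclic carbonyl ylide that adds across the enone C=C of 6 in a concerted, suprafacial [5+2] cycloaddition; the closest known reaction type is the intermolecular cycloaddition of 3-oxidopyrylium ylides with acrylates and vinyl ketones. The single cycloaddition closes the seven-membered carbocycle C1–C7 (and with it the oxygen-bridged tetrahydrofuran) by forming C1–C7 and C5–C6 together, so no ring is closed by a separate exo or endo cyclisation. Regiochemistry follows the polarity of the partners: the enolate-like ylide terminus next to the oxido carbon bonds to the beta carbon of the enone, which puts the acyl-bearing carbon next to the bridgehead remote from the ketone (6-acyl adduct). The E geometry of 6 is transferred, so acyl and 7-methyl are cis and the silyloxyethyl arm is trans to the acyl group; the endo transition state, with the carbonyl under the unsaturated bridge of the ylide and the small methyl instead of the long arm in the endo sector, sets 6-acyl endo, 7-methyl endo and the arm exo relative to the new bridgeheads C1 and C5. The step needs chemoselectivity over ylide dimerisation and a usable rate with a beta,beta-disubstituted acceptor, which excess 6, slow addition of 10 and the 4-methyl group on the ylide should help, and it needs endo selectivity, which rests on the factors named. The partners are achiral, so 12 is racemic.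

Step 7
Reactants: 12 rac-(1S,5S,6S,7S)-7-{2-[(tert-butyldimethylsilyl)oxy]ethyl}-3,7-dimethyl-6-(2-methylpropanoyl)-8-oxabicyclo[3.2.1]oct-3-en-2-one
Product: 14 rac-7-(2-hydroxyethyl)-3,7-dimethyl-6-(2-methylpropanoyl)-4-exo-(phenylsulfanyl)-8-oxabicyclo[3.2.1]octan-2-one (ring configuration as in 12; both C3 epimers), via sulfide 13 (not isolated)
Conditions: PhSH (1.2 equiv), Et3N (0.1 equiv), CH2Cl2, rt; concentrate; HF·pyridine, THF, 0 °C to rt
Reagents that add atoms: benzenethiol Sc1ccccc1
Why: Thia-Michael addition from the exo face masks the enone C=C, so that the later ketyl can cleave only the C–O bond alpha to the ketone and not the allylic one, and fluoride then removes the silyl ether.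

Step 8
Reactants: 14 rac-7-(2-hydroxyethyl)-3,7-dimethyl-6-(2-methylpropanoyl)-4-exo-(phenylsulfanyl)-8-oxabicyclo[3.2.1]octan-2-one
Product: 15 rac-7-(2-iodoethyl)-3,7-dimethyl-6-(2-methylpropanoyl)-4-exo-(phenylsulfanyl)-8-oxabicyclo[3.2.1]octan-2-one (configuration as in 14)
Conditions: I2, PPh3, imidazole, CH2Cl2, 0 °C to rt
Reagents that add atoms: iodine II
Why: Appel iodination converts the primary alcohol into the iodide without touching the ketones or the sulfide.

Step 9
Reactants: 15 rac-7-(2-iodoethyl)-3,7-dimethyl-6-(2-methylpropanoyl)-4-exo-(phenylsulfanyl)-8-oxabicyclo[3.2.1]octan-2-one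
Product: 17 rac-1,8-dihydroxy-3a,6-dimethyl-7-(phenylsulfanyl)-1-(propan-2-yl)octahydroazulen-5(1H)-one (trans-fused; 1-OH cis to 3a-CH3; 8-OH trans to 3a-CH3; PhS cis to 8-OH; both C6 epimers), via samarium enolate 16 (not isolated)
Conditions: SmI2 (2.2 equiv), THF, −78 °C; then HMPA (10 equiv), SmI2 (2.5 equiv), −78 to 0 °C; aq. NH4Cl
Reagents that add atoms: none
Why: Divalent samarium reduces the alpha-alkoxy ketone to its ketyl, which expels the bridging oxygen to leave a trivalent-samarium enolate that protects the ring ketone and a samarium alkoxide on the former bridgehead; with HMPA the primary iodide is then reduced to an alkylsamarium that adds to the isopropyl ketone (samarium Barbier reaction, five-membered ring closed onto the carbonyl carbon), with samarium chelated between that alkoxide and the ketone oxygen and the isopropyl group turned away from the oxygenated carbon, which should place the tertiary hydroxyl cis to the angular methyl, while the trans ring fusion is fixed by the trans arms set in step 6.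

Step 10
Reactants: 17 rac-1,8-dihydroxy-3a,6-dimethyl-7-(phenylsulfanyl)-1-(propan-2-yl)octahydroazulen-5(1H)-one
Product: 19 rac-(1R,3aR,8S,8aS)-1,8-dihydroxy-3a,6-dimethyl-1-(propan-2-yl)-1,2,3,3a,8,8a-hexahydroazulen-5(4H)-one, via sulfone 18 (not isolated)
Conditions: mCPBA (2.2 equiv), NaHCO3, CH2Cl2, 0 °C; then DBU (2 equiv), rt
Reagents that add atoms: none
Why: Oxidation of the sulfide to the sulfone and E1cB loss of benzenesulfinate through the ketone enolate regenerate the enone, and the double bond can only form between C6 and C7.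

Step 11
Reactants: 20 4-hydroxy-3-methoxybenzoic acid (vanillic acid)
Product: 22 4-[(tert-butyldimethylsilyl)oxy]-3-methoxybenzoic acid, via bis-silyl compound 21 (not isolated)
Conditions: TBSCl (2.5 equiv), imidazole, DMF, rt; then AcOH/THF/H2O, rt
Reagents that add atoms: tert-butyldimethylsilyl chloride CC(C)(C)[Si](C)(C)Cl
Why: Both acidic hydroxyls are silylated and the much more labile silyl ester is then hydrolysed selectively, leaving the phenol silyl ether.

Step 12
Reactants: 19 rac-(1R,3aR,8S,8aS)-1,8-dihydroxy-3a,6-dimethyl-1-(propan-2-yl)-1,2,3,3a,8,8a-hexahydroazulen-5(4H)-one; 22 4-[(tert-butyldimethylsilyl)oxy]-3-methoxybenzoic acid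
Product: 23 rac-(3R,3aS,4S,8aR)-3-hydroxy-6,8a-dimethyl-7-oxo-3-(propan-2-yl)-1,2,3,3a,4,7,8,8a-octahydroazulen-4-yl 4-[(tert-butyldimethylsilyl)oxy]-3-methoxybenzoate
Conditions: dicyclohexylcarbodiimide (DCC), DMAP, CH2Cl2, 0 °C to rt
Reagents that add atoms: none
Why: Steglich esterification should acylate only the secondary allylic hydroxyl with retention, because the tertiary hydroxyl is too hindered and the ring carbonyl is still a ketone.

Step 13
Reactants: 23 rac-(3R,3aS,4S,8aR)-3-hydroxy-6,8a-dimethyl-7-oxo-3-(propan-2-yl)-1,2,3,3a,4,7,8,8a-octahydroazulen-4-yl 4-[(tert-butyldimethylsilyl)oxy]-3-methoxybenzoate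
Product: 24 (3R,3aS,4S,7R,8aR)-3,7-dihydroxy-6,8a-dimethyl-3-(propan-2-yl)-1,2,3,3a,4,7,8,8a-octahydroazulen-4-yl 4-[(tert-butyldimethylsilyl)oxy]-3-methoxybenzoate
Conditions: (S)-1-methyl-3,3-diphenyltetrahydro-1H,3H-pyrrolo[1,2-c][1,3,2]oxazaborole [(S)-Me-CBS, 0.5 equiv], BH3·SMe2 (about 0.7 equiv), toluene, −40 °C, run to about half conversion; MeOH; chromatography
Reagents that add atoms: none
Why: Corey–Bakshi–Shibata reduction delivers hydride 1,2 to the enone under catalyst control (alkenyl as the large group) to give the 7R carbinol, which for the enantiomer of 23 drawn is also the face anti to the angular methyl (matched and fast), whereas the antipode is mismatched and should stay behind as ketone or give a C7-epimeric diastereomer, so chromatography should leave 24 as a single enantiomer.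

Step 14
Reactants: 24 (3R,3aS,4S,7R,8aR)-3,7-dihydroxy-6,8a-dimethyl-3-(propan-2-yl)-1,2,3,3a,4,7,8,8a-octahydroazulen-4-yl 4-[(tert-butyldimethylsilyl)oxy]-3-methoxybenzoate
Product: 25 (3R,3aS,4S,7R,8aR)-3,7-dihydroxy-6,8a-dimethyl-3-(propan-2-yl)-1,2,3,3a,4,7,8,8a-octahydroazulen-4-yl 4-hydroxy-3-methoxybenzoate
Conditions: Bu4NF (1.1 equiv), AcOH (1.1 equiv), THF, 0 °C
Reagents that add atoms: none
Why: Buffered fluoride cleaves the aryl silyl ether quickly and should leave the allylic ester and both alcohols untouched.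

**Compound list**

1 | tert-butyl(but-3-yn-1-yloxy)dimethylsilane | C#CCCO[Si](C)(C)C(C)(C)C | starting material
2 | (E)-[4-(tert-butyldimethylsilyloxy)-2-methylbut-1-en-1-yl]dimethylaluminium | C/C(=C\[Al](C)C)CCO[Si](C)(C)C(C)(C)C | intermediate
3 | (E)-tert-butyl[(4-iodo-3-methylbut-3-en-1-yl)oxy]dimethylsilane | C/C(=C\I)CCO[Si](C)(C)C(C)(C)C | intermediate
4 | N-methoxy-N,2-dimethylpropanamide | CC(C)C(=O)N(C)OC | starting material
5 | (E)-[4-(tert-butyldimethylsilyloxy)-2-methylbut-1-en-1-yl]lithium | C/C(=C\[Li])CCO[Si](C)(C)C(C)(C)C | intermediate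
6 | (E)-7-[(tert-butyldimethylsilyl)oxy]-2,5-dimethylhept-4-en-3-one | CC(C)C(=O)/C=C(\C)CCO[Si](C)(C)C(C)(C)C | intermediate
7 | methyl 3-methylfuran-2-carboxylate | COC(=O)c1occc1C | starting material
8 | (3-methylfuran-2-yl)methanol | Cc1ccoc1CO | intermediate
9 | 6-hydroxy-4-methyl-2H-pyran-3(6H)-one (racemic lactol) | CC1=CC(O)OCC1=O | intermediate
10 | 4-methyl-5-oxo-5,6-dihydro-2H-pyran-2-yl acetate (racemic) | CC(=O)OC1OCC(=O)C(C)=C1 | intermediate
11 | 4-methylpyrylium-3-olate | Cc1cc[o+]cc1[O-] | intermediate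
12 | rac-(1S,5S,6S,7S)-7-{2-[(tert-butyldimethylsilyl)oxy]ethyl}-3,7-dimethyl-6-(2-methylpropanoyl)-8-oxabicyclo[3.2.1]oct-3-en-2-one | CC(C)C(=O)[C@@H]1[C@@H]2C=C(C)C(=O)[C@@H](O2)[C@@]1(C)CCO[Si](C)(C)C(C)(C)C | intermediate
13 | rac-7-{2-[(tert-butyldimethylsilyl)oxy]ethyl}-3,7-dimethyl-6-(2-methylpropanoyl)-4-exo-(phenylsulfanyl)-8-oxabicyclo[3.2.1]octan-2-one (both C3 epimers) | CC(C)C(=O)[C@@H]1[C@@H]2[C@@H](Sc3ccccc3)C(C)C(=O)[C@@H](O2)[C@@]1(C)CCO[Si](C)(C)C(C)(C)C | intermediate
14 | rac-7-(2-hydroxyethyl)-3,7-dimethyl-6-(2-methylpropanoyl)-4-exo-(phenylsulfanyl)-8-oxabicyclo[3.2.1]octan-2-one (both C3 epimers) | CC(C)C(=O)[C@@H]1[C@@H]2[C@@H](Sc3ccccc3)C(C)C(=O)[C@@H](O2)[C@@]1(C)CCO | intermediate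
15 | rac-7-(2-iodoethyl)-3,7-dimethyl-6-(2-methylpropanoyl)-4-exo-(phenylsulfanyl)-8-oxabicyclo[3.2.1]octan-2-one (both C3 epimers) | CC(C)C(=O)[C@@H]1[C@@H]2[C@@H](Sc3ccccc3)C(C)C(=O)[C@@H](O2)[C@@]1(C)CCI | intermediate
16 | bis(diiodosamarium) alkoxide–enolate of ring-opened 15 | CC(C)C(=O)[C@@H]1[C@@H](O[Sm](I)I)[C@@H](Sc2ccccc2)C(C)C(O[Sm](I)I)=C[C@@]1(C)CCI | intermediate
17 | rac-1,8-dihydroxy-3a,6-dimethyl-7-(phenylsulfanyl)-1-(propan-2-yl)octahydroazulen-5(1H)-one (trans-fused; both C6 epimers) | O[C@H]1[C@@H](Sc2ccccc2)C(C)C(=O)C[C@@]2(C)CC[C@@](O)(C(C)C)[C@H]12 | intermediate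
18 | rac-7-(benzenesulfonyl)-1,8-dihydroxy-3a,6-dimethyl-1-(propan-2-yl)octahydroazulen-5(1H)-one | O[C@H]1[C@@H](S(=O)(=O)c2ccccc2)C(C)C(=O)C[C@@]2(C)CC[C@@](O)(C(C)C)[C@H]12 | intermediate
19 | rac-(1R,3aR,8S,8aS)-1,8-dihydroxy-3a,6-dimethyl-1-(propan-2-yl)-1,2,3,3a,8,8a-hexahydroazulen-5(4H)-one | O[C@H]1C=C(C)C(=O)C[C@@]2(C)CC[C@@](O)(C(C)C)[C@H]12 | intermediate
20 | 4-hydroxy-3-methoxybenzoic acid | COc1cc(C(=O)O)ccc1O | starting material
21 | tert-butyldimethylsilyl 4-[(tert-butyldimethylsilyl)oxy]-3-methoxybenzoate | COc1cc(C(=O)O[Si](C)(C)C(C)(C)C)ccc1O[Si](C)(C)C(C)(C)C | intermediate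
22 | 4-[(tert-butyldimethylsilyl)oxy]-3-methoxybenzoic acid | COc1cc(C(=O)O)ccc1O[Si](C)(C)C(C)(C)C | intermediate
23 | rac-(3R,3aS,4S,8aR)-3-hydroxy-6,8a-dimethyl-7-oxo-3-(propan-2-yl)-1,2,3,3a,4,7,8,8a-octahydroazulen-4-yl 4-[(tert-butyldimethylsilyl)oxy]-3-methoxybenzoate | COc1cc(C(=O)O[C@H]2C=C(C)C(=O)C[C@@]3(C)CC[C@@](O)(C(C)C)[C@H]23)ccc1O[Si](C)(C)C(C)(C)C | intermediate
24 | (3R,3aS,4S,7R,8aR)-3,7-dihydroxy-6,8a-dimethyl-3-(propan-2-yl)-1,2,3,3a,4,7,8,8a-octahydroazulen-4-yl 4-[(tert-butyldimethylsilyl)oxy]-3-methoxybenzoate | COc1cc(C(=O)O[C@H]2C=C(C)[C@H](O)C[C@@]3(C)CC[C@@](O)(C(C)C)[C@H]23)ccc1O[Si](C)(C)C(C)(C)C | intermediate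
25 | (3R,3aS,4S,7R,8aR)-3,7-dihydroxy-6,8a-dimethyl-3-(propan-2-yl)-1,2,3,3a,4,7,8,8a-octahydroazulen-4-yl 4-hydroxy-3-methoxybenzoate | COc1cc(C(=O)O[C@H]2C=C(C)[C@H](O)C[C@@]3(C)CC[C@@](O)(C(C)C)[C@H]23)ccc1O | target

**Count and risks**

Total step count: 14. Longest linear sequence: 11 steps (7 to 25 through steps 3–10 and 12–14).

Steps most likely to fail:

Step 6. The cycloaddition to the hindered beta,beta-disubstituted isopropyl enone may be too slow. Ylide dimerisation, base-induced E/Z equilibration of 6 or loss of endo selectivity could then take over. Fallback: from 3, iodine–lithium exchange (t-BuLi) and formylation with DMF give the smaller and more electrophilic enal (E)-5-[(tert-butyldimethylsilyl)oxy]-3-methylpent-2-enal F1. Its [5+2] cycloaddition with 10 (Et3N, MeCN) should give rac-(1S,5S,6S,7S)-7-{2-[(tert-butyldimethylsilyl)oxy]ethyl}-3,7-dimethyl-2-oxo-8-oxabicyclo[3.2.1]oct-3-ene-6-carbaldehyde F2. Addition of isopropylmagnesium chloride with CeCl3 (THF, −78 °C) to the aldehyde alone gives rac-7-{2-[(tert-butyldimethylsilyl)oxy]ethyl}-6-(1-hydroxy-2-methylpropyl)-3,7-dimethyl-8-oxabicyclo[3.2.1]oct-3-en-2-one F3. Dess–Martin oxidation returns to the route at 12.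

Step 9. After bridge opening the samarium aldolate may fragment by retro-aldol cleavage, or the alkylsamarium may be protonated before it closes the ring. Fallback: from 15, the bridge is opened with SmI2 alone (THF, −78 °C) and the enolate and alkoxide are silylated in situ (Me3SiCl, Et3N) to the bis(trimethylsilyl) enol ether/ether of the ring-opened iodo ketone F4. Iodine–lithium exchange with t-BuLi (Et2O/pentane, −100 °C) then closes the cyclopentanol by intramolecular addition to the isopropyl ketone, giving the bis(trimethylsilyl) derivative of the cyclised diol F5. Dilute HCl in THF removes both silyl groups and returns to the route at 17.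

Step 13. Catalyst control may compete poorly with the substrate bias, so that the two enantiomers of 23 are not cleanly told apart and 24 is of low enantiomeric purity. Fallback: from 19, the racemate is separated by preparative chromatography on a chiral stationary phase (no new compound, F0). The (1R,3aR,8S,8aS) enantiomer is esterified as in step 12 and reduced under substrate control with NaBH4/CeCl3 (Luche reduction, hydride anti to the angular methyl), returning to the route at 24.

**Further compounds**

F1 | step 6 | (E)-5-[(tert-butyldimethylsilyl)oxy]-3-methylpent-2-enal | O=C/C=C(\C)CCO[Si](C)(C)C(C)(C)C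
F2 | step 6 | rac-(1S,5S,6S,7S)-7-{2-[(tert-butyldimethylsilyl)oxy]ethyl}-3,7-dimethyl-2-oxo-8-oxabicyclo[3.2.1]oct-3-ene-6-carbaldehyde | O=C[C@@H]1[C@@H]2C=C(C)C(=O)[C@@H](O2)[C@@]1(C)CCO[Si](C)(C)C(C)(C)C
F3 | step 6 | rac-7-{2-[(tert-butyldimethylsilyl)oxy]ethyl}-6-(1-hydroxy-2-methylpropyl)-3,7-dimethyl-8-oxabicyclo[3.2.1]oct-3-en-2-one (ring configuration as in 12; both carbinol epimers) | CC(C)C(O)[C@@H]1[C@@H]2C=C(C)C(=O)[C@@H](O2)[C@@]1(C)CCO[Si](C)(C)C(C)(C)C
F4 | step 9 | bis(trimethylsilyl) enol ether/ether of the ring-opened iodo ketone | CC(C)C(=O)[C@@H]1[C@@H](O[Si](C)(C)C)[C@@H](Sc2ccccc2)C(C)C(O[Si](C)(C)C)=C[C@@]1(C)CCI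
F5 | step 9 | bis(trimethylsilyl) derivative of the cyclised diol (silyl enol ether of 17 with 8-O-silyl ether) | C[Si](C)(C)O[C@H]1[C@@H](Sc2ccccc2)C(C)C(O[Si](C)(C)C)=C[C@@]2(C)CC[C@@](O)(C(C)C)[C@H]12
F0 | step 13 | none | none
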